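## Analysis of the target

The target is a tri-ester of (−)-quinic acid: one cyclohexane ring (C1 to C6, quinic acid numbering) with a tertiary hydroxyl and a free carboxyl at C1, (E)-caffeoyl esters at O3 and O5, and a succinic half-ester at O4. Its four stereocentres are C1, C3, C4 and C5: O3 and O4 are cis, O4 and O5 are trans, and the 1-hydroxyl lies on the face of O3 and O4, so that in the chair O3 is axial while O4, O5 and the carboxyl are equatorial. The two caffeoyl groups therefore sit on non-equivalent positions, and the three secondary oxygens must be told apart. The sensitive groups are three vicinal esters that migrate under base once a neighbouring hydroxyl is free, two catechols that oxidise at high pH, two E alkenes that rule out hydrogenolysis, and two free acids. The end game may therefore use only acid and fluoride, and the difficulty lies in the order of three acylations on one triol and in the quaternary carbinol C1. The plan rests on the carbocycle being a 3-deoxyheptulosonic acid closed on itself: C1 is the keto-acid carbon, C2 the terminal chain carbon, and the C1–C2 bond is an aldol bond to a C3 ketone, flanked by the C4/C5 trans-diol.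

## Retrosynthetic reasoning

The last operations form no skeletal bond. Target 18 cannot be exposed to base, so the two tert-butyl–oxygen bonds are cut first in the backward sense, leading to 17, and re-silylating its four phenols leads to 16. This fixes the protecting groups for everything earlier: tert-butyl esters on both carboxyls and silyl ethers on the catechols.

The two caffeoyl ester C–O bonds at O3 and O5 of 16 are cut next, giving diol 11 and two equivalents of acid chloride 15. The cut is at the acyl–oxygen bond and not inside the side chain, because 12 already holds the whole aryl-propenoyl unit with its E alkene; 15 comes from 12 through acid 14, the transient tris-silyl compound 13 losing its silyl ester on work-up. The forward reaction must acylate one axial and one equatorial hydroxyl, leave the tertiary 1-hydroxyl alone, and be faster than any shift of the O4 acyl group.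

The O4 ester of 11 is then disconnected. An acyl group can be placed on the central oxygen only while O3 and O5 are masked, so 11 goes back to bis-silyl ether 10, and 10 to alcohol 7 and half-ester 9. Compound 9 is anhydride 8 opened by one molecule of alcohol, which keeps the second carboxyl of the succinate masked through the later acid chloride chemistry.

Removing the silyl groups and the ester alkyl group takes 7 back to 6 and then to 5. The forward silylation relies on O4 being flanked on both sides and on the tertiary O1 being inert.

In 5 the equatorial C3–H bond is cut: the carbinol is the reduction product of ketone 4. This places a carbonyl next to C2, which turns the C1–C2 bond into an aldol bond.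

Cutting C1–C2 of 4 (a retro-aldol between the carbon alpha to the C3 ketone and the carbinol-acid carbon) unfolds the ring into the seven-carbon chain of 3. There the future C2 is a phosphorylated primary carbinol and the future C3 a secondary carbinol; the enzyme supplies the oxidation, elimination and reduction that turn this into the reacting enolate. One ring, one C–C bond and the C1 stereocentre are gained on an unprotected substrate.

Finally 3 is cut at its C3–C4 bond into the three-carbon enol phosphate 1 and the four-carbon aldehyde 2. C2 of 2 becomes C4 of the target, the aldehyde carbon becomes C5, and C3 of 2 ends as the ketone carbon that is reduced again later.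

## Alternatives that were turned down

Alternative 1: The ring is cut at C1–C6 and C2–C3, a [4+2] disconnection. Forward, buta-1,3-diene A1 would add to the chiral alpha-oxyacrylate (R)-2-tert-butyl-5-methylene-1,3-dioxolan-4-one A2 in a Diels–Alder reaction, on the alkene face away from the tert-butyl group, to give spiro acetal A3.
- For: two skeletal bonds and the C1 centre form in one thermal step, with no protein and no phosphorylated substrate; either enantiomer is available. On scale and robustness it is stronger than the enzymatic aldol.
- Against: A3 holds only C1 and a C4=C5 alkene. O4 and O5 would have to be added trans across the alkene, and O3 at one of two allylic methylenes (C3 or C6) that differ only in their relation to C1. That means a long lactone-directed sequence under substrate control before any ester of the target is in place.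
- Comparison: the chosen route has C4 and C5 fixed before the ring closes, sets C1 in the closure and C3 in the next step, and reaches 5 in three steps. It pays for this with costly substrates and small scale.

Alternative 2: The cut lies in the side chains, at the two C(beta)–aryl bonds. Forward, bis-acrylate A4 would undergo a twofold Heck arylation with silyl-protected 4-bromocatechol A5 under a palladium–phosphine catalyst and an amine base, giving the protected tri-ester A6, which has the structure of 16.
- For: acryloylation of the axial O3 with a small acyl chloride is easier than acylation with 15, and the E geometry follows from syn insertion and syn beta-hydride elimination. On the esterification itself it is the stronger plan.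
- Against: it closes no ring and sets no stereocentre, so the quinate core must still be made. The electron-rich aryl bromide undergoes oxidative addition slowly, so two couplings on one molecule need prolonged heating with amine, and mono-coupled material and palladium residues must be separated from a catechol-rich product. It also rebuilds C–C bonds that 12 already contains.
- Comparison: the chosen strategy places its risk on the carbocycle and acylates directly; the Heck sequence is kept only as the reserve for step 11.

Alternative 3: The ring is cut at C3–C4, the bond of the cis-diol. Forward, the acyclic 1,6-dialdehyde A7 would be closed by a divalent samarium reagent in a pinacol coupling to give A8.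
- For: one step gives the ring, a C–C bond and two carbinol centres, one more stereocentre than the aldol. The chelated samarium diolate favours the cis-diol anti to the C5 benzyloxy group, which is the quinate pattern.
- Against: A7 must carry C1 (a fully substituted alkoxy ester carbon) and C5 in absolute configuration, each from a separate asymmetric step. Its two aldehydes are enolisable, one with an epimerisable alpha-alkoxy centre and the other with a beta-benzyloxy group that can be eliminated. A8 offers O3 and O4 as an undifferentiated diol, and its benzyl ethers can only be removed by hydrogenolysis before any cinnamoyl alkene is present, which leads back to 6.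
- Comparison: the chosen route reaches 6 in four steps and takes its stereocentres from a sugar phosphate and three enzyme active sites.

Key step: step 2

Assumption: DAHP synthase, 3-dehydroquinate synthase, quinate dehydrogenase and formate dehydrogenase are used as recombinant proteins in catalytic amounts, and 1 and 2 are bought as their potassium and sodium salts.

## Route

Step 1
Reactants: 1 phosphoenolpyruvic acid (monopotassium salt); 2 D-erythrose 4-phosphate (sodium salt)
Product: 3 3-deoxy-D-arabino-hept-2-ulosonic acid 7-phosphate, (4R,5S,6R)-4,5,6-trihydroxy-2-oxo-7-phosphonooxyheptanoic acid, drawn open-chain, in water mainly the pyranose hemiketal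
Conditions: DAHP synthase (E. coli AroG), MnCl2 (cat.), bis-tris propane buffer pH 7.0, 25 °C; anion-exchange chromatography
Reagents that add atoms: water, O
Why: Enzymatic aldol-type addition of the shikimate pathway: the methylene carbon of 1 adds to the re face of the aldehyde of 2 while water attacks C2 of 1 and phosphate leaves by C–O cleavage, which makes the addition irreversible; the active site sets the new carbinol (C4 of 3, the later C5) as R, threo to the carbinol that comes from C2 of 2.

Step 2
Reactants: 3 3-deoxy-D-arabino-hept-2-ulosonic acid 7-phosphate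
Product: 4 3-dehydroquinic acid, (1R,3R,4S)-1,3,4-trihydroxy-5-oxocyclohexane-1-carboxylic acid (ketone at C3, hydroxyls at C1, C4 and C5 in quinic numbering)
Conditions: 3-dehydroquinate synthase (E. coli AroB), NAD+ (cat.), CoCl2 (cat.), MOPS buffer pH 7.5, 25 °C; ultrafiltration, solution kept at pH 6–7 and 4 °C
Reagents that add atoms: none
Why: This is the natural reaction of 3-dehydroquinate synthase, closest in type to an intramolecular aldol addition of a ketone enolate to an alpha-keto acid that follows an E1cB loss of phosphate. Enzyme-bound NAD+ oxidises the C5 carbinol of 3 (the future C4), the C6–H next to the new ketone becomes acidic and phosphate leaves from C7 by beta-elimination, and the NADH just formed returns the hydride to C5 with the original configuration. When the pyranose hemiketal opens, the enol ether left behind is the enolate across C6 and C7 of 3 (C3 and C2 of 4), and its terminal carbon adds to the C2 keto-acid carbonyl (C1 of 4) to make the C1–C2 bond. The ring closes in the 6-(enolendo)-exo-trig mode, since both enolate carbons end inside the six-membered ring and the attacked C=O lies outside it. The one new stereocentre, C1, is set by the active site through a chair in which the C4 and C5 hydroxyls already present in 3 are equatorial, so that the carboxylate ends equatorial and the tertiary hydroxyl axial, cis to O4. The step needs a single enolate regiochemistry and a single face of the keto acid: the first is secured because the enolate is born by elimination at C7 and not by deprotonation of a ketone with two alpha positions, the second by the enzyme pocket. No protecting group is needed, and the configuration at the future C4 is not lost because its oxidation is undone within the same catalytic cycle.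

Step 3
Reactants: 4 3-dehydroquinic acid
Product: 5 (−)-quinic acid, (1S,3R,4S,5R)-1,3,4,5-tetrahydroxycyclohexane-1-carboxylic acid
Conditions: quinate dehydrogenase (E. coli YdiB), NADH (cat.), HCO2Na, formate dehydrogenase, phosphate buffer pH 7.0, 30 °C; Dowex 50 (H+ form), crystallisation from aqueous EtOH
Reagents that add atoms: none
Why: NADH-dependent ketone reduction by the dehydrogenase that interconverts 4 and 5 in nature; hydride is delivered to the one face of the C3 carbonyl that gives the axial 3R carbinol cis to O4, and oxidation of formate to CO2 pulls the equilibrium to the alcohol.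

Step 4
Reactants: 5 (−)-quinic acid
Product: 6 tert-butyl quinate (tert-butyl ester of 5, all four hydroxyls free)
Conditions: tBuOC(=NiPr)NHiPr (3 equiv), DMF/THF, 40 °C
Reagents that add atoms: O-tert-butyl-N,N'-diisopropylisourea, CC(C)N=C(OC(C)(C)C)NC(C)C
Why: Isourea esterification: only the carboxylic acid is acidic enough to protonate the isourea, so the tert-butyl group passes to the carboxylate within the ion pair, while the hydroxyls, which would need CuCl or an acid catalyst, stay free.

Step 5
Reactants: 6 tert-butyl quinate
Product: 7 tert-butyl 3,5-bis-O-(tert-butyldimethylsilyl)quinate (O1 and O4 free)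
Conditions: TBSCl (2.3 equiv), imidazole, DMF, 0 °C to rt
Reagents that add atoms: tert-butyldimethylsilyl chloride, CC(C)(C)[Si](C)(C)Cl
Why: Imidazole-catalysed silylation, selective by size: O5 and O3 react, whereas O4 is flanked by both silyloxy groups and the tertiary O1 is inert; the same pattern is known for methyl quinate and methyl shikimate.

Step 6
Reactants: 8 succinic anhydride
Product: 9 4-tert-butoxy-4-oxobutanoic acid (mono-tert-butyl succinate)
Conditions: tBuOH, N-hydroxysuccinimide (cat.), DMAP (cat.), Et3N, toluene, reflux
Reagents that add atoms: tert-butanol, CC(C)(C)O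
Why: Nucleophile-catalysed ring opening of a cyclic anhydride by an alcohol; one acyl group is esterified and the other is released as the free acid, so no diester can form.

Step 7
Reactants: 7 tert-butyl 3,5-bis-O-(tert-butyldimethylsilyl)quinate; 9 4-tert-butoxy-4-oxobutanoic acid
Product: 10 tert-butyl 4-O-(4-tert-butoxy-4-oxobutanoyl)-3,5-bis-O-(tert-butyldimethylsilyl)quinate
Conditions: EDC·HCl, DMAP, CH2Cl2, 0 °C to rt
Reagents that add atoms: none
Why: Steglich esterification: DMAP passes the activated acyl group of 9 on as an acylpyridinium ion that reaches the hindered equatorial O4, the only secondary hydroxyl left; the tertiary O1 next to the ester is far slower.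

Step 8
Reactants: 10 tert-butyl 4-O-(4-tert-butoxy-4-oxobutanoyl)-3,5-bis-O-(tert-butyldimethylsilyl)quinate
Product: 11 tert-butyl 4-O-(4-tert-butoxy-4-oxobutanoyl)quinate (O1, O3 and O5 free)
Conditions: HF·pyridine, pyridine/THF, 0 °C to rt
Reagents that add atoms: none
Why: Fluoride-driven cleavage of the two Si–O bonds in a buffered, slightly acidic medium, in which the alkoxide pathway for a shift of the O4 acyl group to O3 or O5 is suppressed and both tert-butyl esters are stable.

Step 9
Reactants: 12 caffeic acid, (E)-3-(3,4-dihydroxyphenyl)prop-2-enoic acid
Product: 14 (E)-3-[3,4-bis(tert-butyldimethylsilyloxy)phenyl]prop-2-enoic acid, via tris-silylated caffeate 13 (not isolated)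
Conditions: TBSCl (3.5 equiv), imidazole, DMF, rt; then AcOH/THF/H2O, rt
Reagents that add atoms: tert-butyldimethylsilyl chloride, CC(C)(C)[Si](C)(C)Cl
Why: Exhaustive silylation followed by selective hydrolysis: the silyl ester of 13 is far more labile to aqueous acid than the two aryl silyl ethers, so only the carboxyl is set free and the E alkene is untouched.

Step 10
Reactants: 14 (E)-3-[3,4-bis(tert-butyldimethylsilyloxy)phenyl]prop-2-enoic acid
Product: 15 (E)-3-[3,4-bis(tert-butyldimethylsilyloxy)phenyl]prop-2-enoyl chloride
Conditions: (COCl)2, DMF (cat.), CH2Cl2, 0 °C to rt; evaporation, used crude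
Reagents that add atoms: oxalyl chloride, O=C(Cl)C(=O)Cl
Why: Acid chloride formation through the Vilsmeier-type chloroiminium species; the by-products are gases and the aryl silyl ethers tolerate the anhydrous medium.

Step 11
Reactants: 11 tert-butyl 4-O-(4-tert-butoxy-4-oxobutanoyl)quinate; 15 (E)-3-[3,4-bis(tert-butyldimethylsilyloxy)phenyl]prop-2-enoyl chloride (2.6 equiv)
Product: 16 tert-butyl 3,5-bis-O-[(E)-3-(3,4-bis(tert-butyldimethylsilyloxy)phenyl)prop-2-enoyl]-4-O-(4-tert-butoxy-4-oxobutanoyl)quinate
Conditions: pyridine, DMAP (cat.), CH2Cl2, −20 °C to rt
Reagents that add atoms: none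
Why: Acylation of secondary alcohols by an acid chloride under nucleophilic catalysis; the equatorial O5 should react first and the axial O3 second, the tertiary O1 being too hindered, and an excess of 15 from the start lets acylation outrun any shift of the O4 ester.

Step 12
Reactants: 16 tert-butyl 3,5-bis-O-[(E)-3-(3,4-bis(tert-butyldimethylsilyloxy)phenyl)prop-2-enoyl]-4-O-(4-tert-butoxy-4-oxobutanoyl)quinate
Product: 17 tert-butyl 3,5-di-O-[(E)-caffeoyl]-4-O-(4-tert-butoxy-4-oxobutanoyl)quinate (four free phenols)
Conditions: Et3N·3HF, THF, rt, argon
Reagents that add atoms: none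
Why: Aryl silyl ethers are cleaved by fluoride under nearly neutral conditions because phenoxide leaves silicon easily; the esters and tert-butyl groups stay, and no secondary hydroxyl is free to accept a migrating acyl group.

Step 13
Reactants: 17 tert-butyl 3,5-di-O-[(E)-caffeoyl]-4-O-(4-tert-butoxy-4-oxobutanoyl)quinate
Product: 18 3,5-di-O-[(E)-caffeoyl]-4-O-succinoylquinic acid (CNP0133919.1, the target)
Conditions: TFA/CH2Cl2 (1:1), 0 °C to rt, argon; evaporation, reversed-phase chromatography
Reagents that add atoms: none
Why: Acidolysis of the two tert-butyl esters through the tert-butyl cation, which leaves as 2-methylpropene; the cinnamate and succinate esters of secondary alcohols, the catechols and the tertiary carbinol are inert to anhydrous acid, and no base touches the tri-ester.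

## Compound list

1 | phosphoenolpyruvic acid | C=C(OP(=O)(O)O)C(=O)O | starting material
2 | D-erythrose 4-phosphate | O=C[C@H](O)[C@H](O)COP(=O)(O)O | starting material
3 | 3-deoxy-D-arabino-hept-2-ulosonic acid 7-phosphate (open-chain form) | O[C@@H]([C@H](O)CC(=O)C(=O)O)[C@H](O)COP(=O)(O)O | intermediate
4 | 3-dehydroquinic acid | O[C@H]1[C@H](O)C[C@](O)(C(=O)O)CC1=O | intermediate
5 | (−)-quinic acid | O[C@H]1[C@H](O)C[C@](O)(C(=O)O)C[C@H]1O | intermediate
6 | tert-butyl quinate | O[C@H]1[C@H](O)C[C@](O)(C(=O)OC(C)(C)C)C[C@H]1O | intermediate
7 | tert-butyl 3,5-bis-O-(tert-butyldimethylsilyl)quinate | O[C@H]1[C@H](O[Si](C)(C)C(C)(C)C)C[C@](O)(C(=O)OC(C)(C)C)C[C@H]1O[Si](C)(C)C(C)(C)C | intermediate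
8 | succinic anhydride | O=C1CCC(=O)O1 | starting material
9 | 4-tert-butoxy-4-oxobutanoic acid | CC(C)(C)OC(=O)CCC(=O)O | intermediate
10 | tert-butyl 4-O-(4-tert-butoxy-4-oxobutanoyl)-3,5-bis-O-(tert-butyldimethylsilyl)quinate | CC(C)(C)OC(=O)CCC(=O)O[C@H]1[C@H](O[Si](C)(C)C(C)(C)C)C[C@](O)(C(=O)OC(C)(C)C)C[C@H]1O[Si](C)(C)C(C)(C)C | intermediate
11 | tert-butyl 4-O-(4-tert-butoxy-4-oxobutanoyl)quinate | CC(C)(C)OC(=O)CCC(=O)O[C@H]1[C@H](O)C[C@](O)(C(=O)OC(C)(C)C)C[C@H]1O | intermediate
12 | caffeic acid | O=C(O)/C=C/c1ccc(O)c(O)c1 | starting material
13 | tert-butyldimethylsilyl (E)-3-[3,4-bis(tert-butyldimethylsilyloxy)phenyl]prop-2-enoate | CC(C)(C)[Si](C)(C)OC(=O)/C=C/c1ccc(O[Si](C)(C)C(C)(C)C)c(O[Si](C)(C)C(C)(C)C)c1 | intermediate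
14 | (E)-3-[3,4-bis(tert-butyldimethylsilyloxy)phenyl]prop-2-enoic acid | O=C(O)/C=C/c1ccc(O[Si](C)(C)C(C)(C)C)c(O[Si](C)(C)C(C)(C)C)c1 | intermediate
15 | (E)-3-[3,4-bis(tert-butyldimethylsilyloxy)phenyl]prop-2-enoyl chloride | O=C(Cl)/C=C/c1ccc(O[Si](C)(C)C(C)(C)C)c(O[Si](C)(C)C(C)(C)C)c1 | intermediate
16 | tert-butyl 3,5-bis-O-[(E)-3-(3,4-bis(tert-butyldimethylsilyloxy)phenyl)prop-2-enoyl]-4-O-(4-tert-butoxy-4-oxobutanoyl)quinate | CC(C)(C)OC(=O)CCC(=O)O[C@H]1[C@H](OC(=O)/C=C/c2ccc(O[Si](C)(C)C(C)(C)C)c(O[Si](C)(C)C(C)(C)C)c2)C[C@](O)(C(=O)OC(C)(C)C)C[C@H]1OC(=O)/C=C/c1ccc(O[Si](C)(C)C(C)(C)C)c(O[Si](C)(C)C(C)(C)C)c1 | intermediate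
17 | tert-butyl 3,5-di-O-[(E)-caffeoyl]-4-O-(4-tert-butoxy-4-oxobutanoyl)quinate | CC(C)(C)OC(=O)CCC(=O)O[C@H]1[C@H](OC(=O)/C=C/c2ccc(O)c(O)c2)C[C@](O)(C(=O)OC(C)(C)C)C[C@H]1OC(=O)/C=C/c1ccc(O)c(O)c1 | intermediate
18 | 3,5-di-O-[(E)-caffeoyl]-4-O-succinoylquinic acid | O=C(O)CCC(=O)O[C@H]1[C@H](OC(=O)/C=C/c2ccc(O)c(O)c2)C[C@](O)(C(=O)O)C[C@H]1OC(=O)/C=C/c1ccc(O)c(O)c1 | target

## Step count and least certain steps

Total step count: 13. Longest linear sequence: 10 steps (steps 1, 2, 3, 4, 5, 7, 8, 11, 12 and 13); steps 6, 9 and 10 are side branches.

Step 2 (key step). Turnover may stall when the enzyme loses its bound NAD+ or its divalent metal during a long incubation. The beta-hydroxy ketone product may also lose its C1 hydroxyl by base-promoted dehydration during concentration and isolation. The fallback sets out from 3 and comes back at 5. The synthase is run in the same vessel as quinate dehydrogenase, NADH, sodium formate and formate dehydrogenase at pH 7, so that 4 is reduced as fast as it forms and never has to survive isolation. The design changes from isolating a labile ketone to trapping it, and it makes no new compound (F0).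

Step 4. Poor solubility of the polar acid may slow the transfer of the tert-butyl group, so that the isourea decays to 2-methylpropene before the acid is consumed. The fallback sets out from 5 and comes back at 7 by reversing the order of the two protections. Treating 5 with excess TBSCl and imidazole in DMF should give the silyl ester tert-butyldimethylsilyl 3,5-bis-O-(tert-butyldimethylsilyl)quinate F1. Its silyl ester is hydrolysed with aqueous acetic acid in THF to the lipophilic acid 3,5-bis-O-(tert-butyldimethylsilyl)quinic acid F2. F2 is then esterified with the same isourea in CH2Cl2 to give 7.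

Step 7. Acyl transfer to the flanked O4 may be slow enough for the activated acid to rearrange to an N-acylurea, or for a silyl group to shift from O3 or O5 to O4 under DMAP. The fallback sets out from 7 and comes back at 10. O4 is acylated with the small cyclic anhydride 8 (DMAP, Et3N, CH2Cl2, 40 °C) to give the half-ester tert-butyl 4-O-(3-carboxypropanoyl)-3,5-bis-O-(tert-butyldimethylsilyl)quinate F3. The new carboxyl of F3 is then esterified with O-tert-butyl-N,N'-diisopropylisourea in CH2Cl2.

Step 8. The succinoyl group may shift from O4 to a freshly freed neighbouring hydroxyl, and the hindered silyl ethers may cleave incompletely within the time the substrate tolerates. The fallback sets out from 6 and comes back at 11 with a more labile silyl group. Silylation of 6 with Et3SiCl (2.2 equiv) and imidazole in DMF at −20 °C should give tert-butyl 3,5-bis-O-(triethylsilyl)quinate F4. Acylation of F4 with 9 as in step 7 gives tert-butyl 4-O-(4-tert-butoxy-4-oxobutanoyl)-3,5-bis-O-(triethylsilyl)quinate F5. F5 is unmasked with AcOH/THF/H2O at rt, conditions under which acyl migration is slow.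

Step 11. Acylation of the axial O3 by the electron-rich, bulky acid chloride may be incomplete. Forcing it may acylate O1 or give the O4 ester time to shift under pyridine and DMAP. The fallback sets out from 11 and comes back at 16 by building the cinnamoyl units on the ring. Acryloyl chloride and iPr2NEt in CH2Cl2 at −40 °C should give tert-butyl 3,5-di-O-acryloyl-4-O-(4-tert-butoxy-4-oxobutanoyl)quinate F6. Twofold Heck arylation of F6 with 4-bromo-1,2-bis(tert-butyldimethylsilyloxy)benzene F7 (from 4-bromocatechol, TBSCl and imidazole) under Pd(OAc)2, P(o-tolyl)3 and Et3N in MeCN at 85 °C gives 16.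

## Further compounds

F0 | step 2 | none | none
F1 | step 4 | tert-butyldimethylsilyl 3,5-bis-O-(tert-butyldimethylsilyl)quinate | O[C@H]1[C@H](O[Si](C)(C)C(C)(C)C)C[C@](O)(C(=O)O[Si](C)(C)C(C)(C)C)C[C@H]1O[Si](C)(C)C(C)(C)C
F2 | step 4 | 3,5-bis-O-(tert-butyldimethylsilyl)quinic acid | O[C@H]1[C@H](O[Si](C)(C)C(C)(C)C)C[C@](O)(C(=O)O)C[C@H]1O[Si](C)(C)C(C)(C)C
F3 | step 7 | tert-butyl 4-O-(3-carboxypropanoyl)-3,5-bis-O-(tert-butyldimethylsilyl)quinate | O=C(O)CCC(=O)O[C@H]1[C@H](O[Si](C)(C)C(C)(C)C)C[C@](O)(C(=O)OC(C)(C)C)C[C@H]1O[Si](C)(C)C(C)(C)C
F4 | step 8 | tert-butyl 3,5-bis-O-(triethylsilyl)quinate | O[C@H]1[C@H](O[Si](CC)(CC)CC)C[C@](O)(C(=O)OC(C)(C)C)C[C@H]1O[Si](CC)(CC)CC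
F5 | step 8 | tert-butyl 4-O-(4-tert-butoxy-4-oxobutanoyl)-3,5-bis-O-(triethylsilyl)quinate | CC(C)(C)OC(=O)CCC(=O)O[C@H]1[C@H](O[Si](CC)(CC)CC)C[C@](O)(C(=O)OC(C)(C)C)C[C@H]1O[Si](CC)(CC)CC
F6 | step 11 | tert-butyl 3,5-di-O-acryloyl-4-O-(4-tert-butoxy-4-oxobutanoyl)quinate | CC(C)(C)OC(=O)CCC(=O)O[C@H]1[C@H](OC(=O)C=C)C[C@](O)(C(=O)OC(C)(C)C)C[C@H]1OC(=O)C=C
F7 | step 11 | 4-bromo-1,2-bis(tert-butyldimethylsilyloxy)benzene | Brc1ccc(O[Si](C)(C)C(C)(C)C)c(O[Si](C)(C)C(C)(C)C)c1
A1 | alternative 1 | buta-1,3-diene | C=CC=C
A2 | alternative 1 | (R)-2-tert-butyl-5-methylene-1,3-dioxolan-4-one | C=C1O[C@@H](C(C)(C)C)OC1=O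
A3 | alternative 1 | spiro adduct, pivalaldehyde acetal of (S)-1-hydroxycyclohex-3-ene-1-carboxylic acid | C1=CC[C@@]2(O[C@@H](C(C)(C)C)OC2=O)CC1
A4 | alternative 2 | tert-butyl 3,5-di-O-acryloyl-4-O-(4-tert-butoxy-4-oxobutanoyl)quinate | CC(C)(C)OC(=O)CCC(=O)O[C@H]1[C@H](OC(=O)C=C)C[C@](O)(C(=O)OC(C)(C)C)C[C@H]1OC(=O)C=C
A5 | alternative 2 | 4-bromo-1,2-bis(tert-butyldimethylsilyloxy)benzene | Brc1ccc(O[Si](C)(C)C(C)(C)C)c(O[Si](C)(C)C(C)(C)C)c1
A6 | alternative 2 | fully protected 3,5-di-O-caffeoyl-4-O-succinoylquinate | CC(C)(C)OC(=O)CCC(=O)O[C@H]1[C@H](OC(=O)/C=C/c2ccc(O[Si](C)(C)C(C)(C)C)c(O[Si](C)(C)C(C)(C)C)c2)C[C@](O)(C(=O)OC(C)(C)C)C[C@H]1OC(=O)/C=C/c1ccc(O[Si](C)(C)C(C)(C)C)c(O[Si](C)(C)C(C)(C)C)c1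
A7 | alternative 3 | tert-butyl 2,4-bis(benzyloxy)-5-oxo-2-(2-oxoethyl)pentanoate (the C3–C4 seco-dialdehyde of A8) | O=C[C@H](OCc1ccccc1)C[C@](OCc1ccccc1)(C(=O)OC(C)(C)C)CC=O
A8 | alternative 3 | tert-butyl 1,5-di-O-benzylquinate | O[C@H]1[C@H](OCc2ccccc2)C[C@](OCc2ccccc2)(C(=O)OC(C)(C)C)C[C@H]1O
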